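## Analysis of the target

The target, C30H38O9, is a para-depside whose only rings are two benzene rings. The acyl carbon of ring A (a 2-hydroxy-4-methoxy-6-(2-oxoheptyl)benzoyl unit) is bound to the oxygen para to the carboxyl group of ring B (a 2-methoxy-6-(2-oxoheptyl)benzoic acid). There is no stereocentre and no stereogenic double bond, so the whole difficulty is constitutional and chemoselective.

Numbering used throughout: in each half C1 is the carboxyl carbon and C2 to C7 are the ring carbons, starting at the one that bears C1. C8 is the benzylic CH2, C9 the ketone and C10 to C14 the pentyl chain. Ring B carries primes.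

The feature that decides the strategy is the oxygen pattern of ring A. Oxygen sits on every second carbon from the ester carbon C1 through C3 (OH) and C5 (OMe) to the side-chain ketone C9. The one gap is C7, the carbon bound to C2. Ring A with its ester and side chain is therefore a 3,5,7,9-tetraoxotetradecanoyl chain closed once, C2 to C7, and ring B is the same chain again. The halves differ only in the register of methylation: O-5 is methylated and O-3 free in ring A, while O-3' is methylated and O-5' acylated in ring B.

The aryl ester C1–O-5' is flanked by two ortho substituents, so it forms slowly, yet it is an activated ester with an internal nucleophile. The enol oxygen of C9 can close a six-membered ring on C1, which gives a 3-pentylisocoumarin and expels ring B. The free acid C1' can do the same with C9'.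

The synthesis must therefore meet three demands:
- make a hindered ester without ever activating a keto acid;
- tell four phenolic oxygens apart without long protecting-group sequences;
- end under nearly neutral conditions.

## Retrosynthetic reasoning

**17 back to 16 and 15 (unmasking).** The last bonds cut are the benzyl–oxygen bond of the ester at C1' and the two dioxolanes at C9 and C9'. Hydrogenolysis of 16 is placed last because it is neutral, so the keto acid 17 never meets acid or base. The ketals of 15 are removed one step earlier, while C1' is still an ester that cannot lactonise by dehydration.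

**15 back to 14 (O-5–CH3 bond).** In 14 the O-3 hydroxyl is chelated to the depside carbonyl, and the para O-5 hydroxyl is the only free, acidic phenol. One substrate-controlled methylation is enough and no phenol protecting group is needed on ring A. The ketals must still be present, because a free C9 ketone would give an enolate that attacks C1.

**14 back to 13, 12, and then 11 plus 8 (key disconnection).** Two bonds are cut together: the ring bond C2–C7 of ring A and the depside bond C1–O-5'.
- Cutting C2–C7 unfolds ring A into the aryl trioxo ester 13.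
- Cutting C1–O-5' turns 13 into the acylketene 12 and the phenol 8.
- 12 is stored as the dioxinone 11.

The cut is made here because the hindrance that makes the ester hard to form does not exist yet. C1 is an sp-hybridised, unhindered ketene carbon when the ester is made, and the two ortho substituents appear only afterwards. No keto acid is ever activated. The forward step has to capture 12 with a phenol and then fold 13 in the single register C2 to C7. The dioxolane at C9 enforces this register.

**11 back to 10 plus 3, and 10 back to 9.** The chain is cut at C6–C7 and at C4–C5. Both bonds are Claisen-type acylations of dioxinone enolates. C1 to C4 come from the commodity heterocycle 9, C5 and C6 from an acetyl unit, and C7 to C14 from the acyl donor 3.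

**8 back to 7, 6 and 5 (ring B).** The benzyl ester is cut first. Then the ring bond C2'–C7' is cut, which unfolds ring B into the chain 6, and 6 is stored as the 2-pyrone 5. A 4-methoxy-2-pyrone is chosen instead of a second dioxinone because it already holds the methylation register of ring B. Its methoxy group sits on C3', and its ring oxygen on C5' is released as the one free phenol. No protection or selective methylation is then needed on ring B.

**5 back to 4 plus 3.** The bond C6'–C7' is cut. The commercial pyrone 4 holds C1' to C6', and the same acyl donor 3 delivers C7' to C14'.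

**3 back to 2 and 1.** The amide and the dioxolane are removed, which leads to the commercial β-keto ester 1. It holds C7 to C14 with both oxygens in place.

## Alternatives that were turned down

**Alternative 1:** The textbook route cuts only C1–O-5', between two finished aromatic halves. These are 2-hydroxy-4-methoxy-6-(2-oxoheptyl)benzoic acid A1 and benzyl 4-hydroxy-2-methoxy-6-(2-oxoheptyl)benzoate A2. The forward key step is an esterification through a carbodiimide or a mixed anhydride, followed by hydrogenolysis. Each half would come from an orsellinate-type o-toluate by phenol protection, lateral lithiation, hexanoylation and deprotection.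
- Any activated form of A1 carries the C9 enol within reach of C1 and should collapse to 8-hydroxy-6-methoxy-3-pentylisocoumarin A3 faster than a hindered phenol can attack a di-ortho-substituted acyl group.
- The strong base of the side-chain step forces separate protecting-group sequences on both halves.
- The two methylation registers need two different selective schemes.
- The step count per half is about that of the whole route below.

**Alternative 2:** Ring A is cut at C2–C3 and C6–C7, a Diels-Alder benzannulation on an ester already in place. 4-(2-Pentyl-1,3-dioxolan-2-yl)but-2-ynoic acid A4 would be esterified with 8 to the aryl ynoate A5. A5 would be heated with 5,5-dimethyl-1,3-bis(trimethylsilyloxy)cyclohexa-1,3-diene A6. Cycloaddition, cycloreversion with loss of the gem-dimethyl bridge, and desilylation would give 14. The regiochemistry is sound and the unhindered ynoic acid esterifies easily.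
- A4 costs three further steps from 3 (reduction, alkyne homologation, carboxylation), and A6 one more.
- The ester and the ring are made in two operations instead of one.
- The β-carbon of A5 bears a neopentyl-type CH2–C(ketal) group, so high temperature is needed.
- At that temperature the propargylic C8 hydrogens can shift to the allenoate, and the silyl enol ether can add in a Michael sense.

**Alternative 3:** Both C8–C9 bonds are cut at the end. Benzyl 4-[(2-hydroxy-4-methoxy-6-methylbenzoyl)oxy]-2-methoxy-6-methylbenzoate A7, a simple methyl depside, would be deprotonated at both benzylic methyl groups with an amide base. It would then be acylated twice with a hexanoyl donor to give 16. This is very short on paper.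
- A benzylic anion ortho to an aryl ester can expel the ring B phenoxide.
- The depside carbonyl is the best electrophile in the flask for every carbanion present.
- Each C9 enolate formed by the acylation is set up to close on C1, giving A3 with loss of ring B.
- The free O-3 hydroxyl consumes base and lowers the acidity of the ring A methyl group.

Key step: step 8

Remark on the chemistry: the SMILES holds no stereocentre. The target is taken as the open keto acid, and all poly-β-carbonyl compounds are drawn in their keto forms although they are largely enolised.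

## Route

Step 1
Reactants: 1 ethyl 3-oxooctanoate
Product: 2 ethyl 2-(2-pentyl-1,3-dioxolan-2-yl)acetate
Conditions: HOCH2CH2OH (2 equiv), TsOH·H2O (cat.), toluene, reflux, Dean-Stark trap
Reagents that add atoms: ethylene glycol, OCCO
Why: Acid-catalysed ketalisation of a β-keto ester with azeotropic removal of water; the ketone reacts and the ester does not. The dioxolane is the mask that later fixes the folding register at C9 and C9'.

Step 2
Reactants: 2 ethyl 2-(2-pentyl-1,3-dioxolan-2-yl)acetate
Product: 3 N-methoxy-N-methyl-2-(2-pentyl-1,3-dioxolan-2-yl)acetamide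
Conditions: MeNH(OMe)·HCl (1.5 equiv), iPrMgCl (3 equiv), THF, −20 to 0 °C
Reagents that add atoms: N,O-dimethylhydroxylamine hydrochloride, CNOC.Cl
Why: Aminolysis of the ester by the chloromagnesium amide, the usual entry to the Weinreb ketone synthesis; the magnesium amide is too weakly basic to start β-elimination of the ketal. One acyl donor serves both halves of the target.

Step 3
Reactants: 4 4-methoxy-6-methyl-2H-pyran-2-one; 3 N-methoxy-N-methyl-2-(2-pentyl-1,3-dioxolan-2-yl)acetamide
Product: 5 4-methoxy-6-[2-oxo-3-(2-pentyl-1,3-dioxolan-2-yl)propyl]-2H-pyran-2-one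
Conditions: LiN(SiMe3)2 (1.15 equiv), THF, −78 °C; then 3, −78 to −20 °C; aq. NH4Cl
Reagents that add atoms: none
Why: Lateral (vinylogous) deprotonation of the 6-methyl group of 4 gives the extended dienolate, which acylates at the exocyclic carbon in a Weinreb ketone synthesis and forms C6'–C7'. The chelated tetrahedral adduct lasts until the quench, so over-addition and proton transfer from the acidic product are avoided.

Step 4
Reactants: 5 4-methoxy-6-[2-oxo-3-(2-pentyl-1,3-dioxolan-2-yl)propyl]-2H-pyran-2-one
Product: 7 4-hydroxy-2-methoxy-6-[(2-pentyl-1,3-dioxolan-2-yl)methyl]benzoic acid, via ring-opened methoxy dioxo enoate 6 (not isolated)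
Conditions: 2 M aq. KOH, THF, 20 to 45 °C; then 1 M HCl, 0 °C, to pH 4
Reagents that add atoms: potassium hydroxide, [K+].[OH-]
Why: Base-induced pyrone-to-resorcylate ring transformation: hydroxide opens the lactone at C1', the vinylogous enolate of 6 attacks the C7' ketone through C2' (intramolecular aldol, 6-(enolexo)-exo-trig), and dehydration aromatises. As a carboxylate C1' is no electrophile, so the Claisen mode C6' to C1' is shut, and the C5'–C7' diketonate keeps C8' from being deprotonated, which protects the ketal from β-elimination. The enol ether keeps the methyl group on O-3', and the former ring oxygen appears as the single free phenol O-5'H.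

Step 5
Reactants: 7 4-hydroxy-2-methoxy-6-[(2-pentyl-1,3-dioxolan-2-yl)methyl]benzoic acid
Product: 8 benzyl 4-hydroxy-2-methoxy-6-[(2-pentyl-1,3-dioxolan-2-yl)methyl]benzoate
Conditions: BnBr (1.05 equiv), KHCO3 (1.2 equiv), DMF, 25 °C
Reagents that add atoms: benzyl bromide, BrCc1ccccc1
Why: SN2 alkylation of the carboxylate, which bypasses the hindered carbonyl carbon. KHCO3 is too weak to deprotonate the phenol to any useful extent, so O-5'H stays free.

Step 6
Reactants: 9 2,2,6-trimethyl-4H-1,3-dioxin-4-one
Product: 10 2,2-dimethyl-6-(2-oxopropyl)-4H-1,3-dioxin-4-one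
Conditions: 9 (2 equiv), LiN(SiMe3)2 (2 equiv), THF, −78 °C; AcCl (1 equiv), −78 °C; aq. NH4Cl
Reagents that add atoms: acetyl chloride, CC(=O)Cl
Why: γ-Deprotonation of 9 gives the lithium dienolate, which is C-acylated at the exocyclic carbon (vinylogous Claisen condensation) and forms C4–C5. Two equivalents of dienolate are used because 10 is more acidic than 9.

Step 7
Reactants: 10 2,2-dimethyl-6-(2-oxopropyl)-4H-1,3-dioxin-4-one; 3 N-methoxy-N-methyl-2-(2-pentyl-1,3-dioxolan-2-yl)acetamide
Product: 11 2,2-dimethyl-6-[2,4-dioxo-5-(2-pentyl-1,3-dioxolan-2-yl)pentyl]-4H-1,3-dioxin-4-one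
Conditions: LiN(iPr)2 (2.2 equiv), THF, −78 to −40 °C; then 3, −78 to −10 °C; aq. NH4Cl
Reagents that add atoms: none
Why: The dianion of 10 reacts at the carbanion formed last, the terminal C6, as in the γ-acylation of β-dicarbonyl dianions, here run as a Weinreb ketone synthesis that forms C6–C7. The dioxinone stays closed at low temperature and stores C1 to C3 as a latent acylketene.

Step 8
Reactants: 11 2,2-dimethyl-6-[2,4-dioxo-5-(2-pentyl-1,3-dioxolan-2-yl)pentyl]-4H-1,3-dioxin-4-one; 8 benzyl 4-hydroxy-2-methoxy-6-[(2-pentyl-1,3-dioxolan-2-yl)methyl]benzoate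
Product: 14 benzyl 4-({2,4-dihydroxy-6-[(2-pentyl-1,3-dioxolan-2-yl)methyl]benzoyl}oxy)-2-methoxy-6-[(2-pentyl-1,3-dioxolan-2-yl)methyl]benzoate, via acylketene 12 (not isolated), via aryl trioxo ester 13 (not isolated)
Conditions: 8 (1.5 equiv, concentrated in toluene), 110 °C, slow addition of 11 (1 equiv), N2 sweep; cool to 20 °C; Et3N (0.3 equiv), 4 Å molecular sieves, toluene–CH2Cl2, 20 °C; filtration through SiO2
Reagents that add atoms: none
Why: Proposed new method: thermal retro-[4+2] cleavage of the dioxinone ring of 11 expels the acetonide as acetone and gives acylketene 12, whose unhindered sp carbon C1 is captured by the only O–H group of 8 to make the depside bond C1–O-5' as the aryl 3,5,7-trioxo ester 13. With catalytic Et3N the C2 enolate of 13 adds to the C7 ketone, and dehydration plus enolisation of C3 and C5 gives ring A, so the hindered ester and the ring that hinders it are made in one operation and in that order. The closest known reaction types are the same thermolysis, trapping and aromatisation cascade of β,δ-diketo-dioxinones with aliphatic alcohols, and the acetoacetylation of phenols with 9; new here are the phenol as the trap in the cascade and an aryl ester that must survive the aromatisation. The one ring closed is the six-membered carbocycle, by a 6-(enolexo)-exo-trig aldol addition C2 to C7, and no stereocentre survives the dehydration. The folding register is secured by the dioxolane at C9, which removes the electrophile of the C4 to C9 mode and the acidity at C8 that the C8 to C3 mode needs, so that C2 to C7 is the only aldol left. The trapping needs no site selection because 8 has one hydroxyl group and its benzyl ester is di-ortho-substituted and inert. The step must beat closure of the C5 enol oxygen on C1 (from 12 directly, or from 13 after E1cB loss of the phenoxide) and the Claisen mode C6 to C1; the concentrated excess of 8, the slow addition of 11 and a weak base in an aprotic medium are chosen so that any ketene that is re-formed is recaptured by 8. The precursor 11 is an acyclic chain on a commodity heterocycle, while the product holds the full C30 skeleton with every oxygen in place.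

Step 9
Reactants: 14 benzyl 4-({2,4-dihydroxy-6-[(2-pentyl-1,3-dioxolan-2-yl)methyl]benzoyl}oxy)-2-methoxy-6-[(2-pentyl-1,3-dioxolan-2-yl)methyl]benzoate
Product: 15 benzyl 4-({2-hydroxy-4-methoxy-6-[(2-pentyl-1,3-dioxolan-2-yl)methyl]benzoyl}oxy)-2-methoxy-6-[(2-pentyl-1,3-dioxolan-2-yl)methyl]benzoate
Conditions: MeI (1.1 equiv), K2CO3 (1.1 equiv), acetone, 20 °C
Reagents that add atoms: iodomethane, CI
Why: Williamson ether synthesis under substrate control: O-3H is chelated to the depside carbonyl, so the para O-5H is the more acidic and the only accessible phenol. The para phenoxide deactivates C1 toward nucleophiles, and the ketals keep C8 non-acidic, so K2CO3 cannot start an enolate attack on the depside.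

Step 10
Reactants: 15 benzyl 4-({2-hydroxy-4-methoxy-6-[(2-pentyl-1,3-dioxolan-2-yl)methyl]benzoyl}oxy)-2-methoxy-6-[(2-pentyl-1,3-dioxolan-2-yl)methyl]benzoate
Product: 16 benzyl 4-{[2-hydroxy-4-methoxy-6-(2-oxoheptyl)benzoyl]oxy}-2-methoxy-6-(2-oxoheptyl)benzoate
Conditions: TsOH·H2O (cat.), acetone–H2O 10:1, 20 to 35 °C; NaHCO3 quench as soon as complete
Reagents that add atoms: water, O
Why: Acid-catalysed hydrolysis of two dialkyl-ketone dioxolanes; both esters are di-ortho-substituted and should be inert to dilute acid at room temperature. The run is kept short and is quenched at once, because long exposure to acid would favour enol lactonisation onto C1.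

Step 11
Reactants: 16 benzyl 4-{[2-hydroxy-4-methoxy-6-(2-oxoheptyl)benzoyl]oxy}-2-methoxy-6-(2-oxoheptyl)benzoate
Product: 17 4-{[2-hydroxy-4-methoxy-6-(2-oxoheptyl)benzoyl]oxy}-2-methoxy-6-(2-oxoheptyl)benzoic acid (target)
Conditions: H2 (1 atm), Pd/C (10 wt% Pd), EtOAc, 20 °C
Reagents that add atoms: none
Why: Hydrogenolysis of the benzyl ester under neutral conditions; aliphatic ketones, the aryl ester and the aryl ethers are not reduced at atmospheric pressure. Neither acid nor base meets the keto acid, so lactonisation and depside cleavage are avoided.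

## Compound list

1 | ethyl 3-oxooctanoate | CCCCCC(=O)CC(=O)OCC | starting material
2 | ethyl 2-(2-pentyl-1,3-dioxolan-2-yl)acetate | CCCCCC1(CC(=O)OCC)OCCO1 | intermediate
3 | N-methoxy-N-methyl-2-(2-pentyl-1,3-dioxolan-2-yl)acetamide | CCCCCC1(CC(=O)N(C)OC)OCCO1 | intermediate
4 | 4-methoxy-6-methyl-2H-pyran-2-one | COC1=CC(=O)OC(C)=C1 | starting material
5 | 4-methoxy-6-[2-oxo-3-(2-pentyl-1,3-dioxolan-2-yl)propyl]-2H-pyran-2-one | CCCCCC1(CC(=O)CC2=CC(OC)=CC(=O)O2)OCCO1 | intermediate
6 | (2E)-3-methoxy-5,7-dioxo-8-(2-pentyl-1,3-dioxolan-2-yl)oct-2-enoic acid (present as its potassium salt) | CCCCCC1(OCCO1)CC(=O)CC(=O)C/C(OC)=C\C(=O)O | intermediate (not isolated)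
7 | 4-hydroxy-2-methoxy-6-[(2-pentyl-1,3-dioxolan-2-yl)methyl]benzoic acid | CCCCCC1(OCCO1)Cc1cc(O)cc(OC)c1C(=O)O | intermediate
8 | benzyl 4-hydroxy-2-methoxy-6-[(2-pentyl-1,3-dioxolan-2-yl)methyl]benzoate | CCCCCC1(OCCO1)Cc1cc(O)cc(OC)c1C(=O)OCc1ccccc1 | intermediate
9 | 2,2,6-trimethyl-4H-1,3-dioxin-4-one | CC1=CC(=O)OC(C)(C)O1 | starting material
10 | 2,2-dimethyl-6-(2-oxopropyl)-4H-1,3-dioxin-4-one | CC(=O)CC1=CC(=O)OC(C)(C)O1 | intermediate
11 | 2,2-dimethyl-6-[2,4-dioxo-5-(2-pentyl-1,3-dioxolan-2-yl)pentyl]-4H-1,3-dioxin-4-one | CCCCCC1(OCCO1)CC(=O)CC(=O)CC1=CC(=O)OC(C)(C)O1 | intermediate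
12 | 8-(2-pentyl-1,3-dioxolan-2-yl)oct-1-ene-1,3,5,7-tetraone (acylketene) | O=C=CC(=O)CC(=O)CC(=O)CC1(CCCCC)OCCO1 | intermediate (not isolated)
13 | benzyl 2-methoxy-6-[(2-pentyl-1,3-dioxolan-2-yl)methyl]-4-{[3,5,7-trioxo-8-(2-pentyl-1,3-dioxolan-2-yl)octanoyl]oxy}benzoate | CCCCCC1(OCCO1)CC(=O)CC(=O)CC(=O)CC(=O)Oc1cc(CC2(CCCCC)OCCO2)c(C(=O)OCc2ccccc2)c(OC)c1 | intermediate (not isolated)
14 | benzyl 4-({2,4-dihydroxy-6-[(2-pentyl-1,3-dioxolan-2-yl)methyl]benzoyl}oxy)-2-methoxy-6-[(2-pentyl-1,3-dioxolan-2-yl)methyl]benzoate | CCCCCC1(OCCO1)Cc1cc(O)cc(O)c1C(=O)Oc1cc(CC2(CCCCC)OCCO2)c(C(=O)OCc2ccccc2)c(OC)c1 | intermediate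
15 | benzyl 4-({2-hydroxy-4-methoxy-6-[(2-pentyl-1,3-dioxolan-2-yl)methyl]benzoyl}oxy)-2-methoxy-6-[(2-pentyl-1,3-dioxolan-2-yl)methyl]benzoate | CCCCCC1(OCCO1)Cc1cc(OC)cc(O)c1C(=O)Oc1cc(CC2(CCCCC)OCCO2)c(C(=O)OCc2ccccc2)c(OC)c1 | intermediate
16 | benzyl 4-{[2-hydroxy-4-methoxy-6-(2-oxoheptyl)benzoyl]oxy}-2-methoxy-6-(2-oxoheptyl)benzoate | CCCCCC(=O)Cc1cc(OC)cc(O)c1C(=O)Oc1cc(CC(=O)CCCCC)c(C(=O)OCc2ccccc2)c(OC)c1 | intermediate
17 | 4-{[2-hydroxy-4-methoxy-6-(2-oxoheptyl)benzoyl]oxy}-2-methoxy-6-(2-oxoheptyl)benzoic acid | CCCCCC(=O)Cc1cc(OC)cc(O)c1C(=O)Oc1cc(CC(=O)CCCCC)c(C(=O)O)c(OC)c1 | target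

## Step count and least certain steps

Total step count: 11. Longest linear sequence: 9 steps (steps 1, 2, 3, 4, 5, 8, 9, 10, 11). Steps 6 and 7 run in parallel, and compound 3 is used in both branches.

**Step 8 (key step, proposed new method).** Four processes can take material away.
- The ketene can be captured internally by the C5 enol oxygen before the less nucleophilic phenol arrives.
- The ester formation can reverse by E1cB loss of the rather good phenoxide leaving group during the base-induced aromatisation, followed by the same internal capture.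
- A Claisen-type closure C6 to C1 can occur with loss of the phenoxide.
- Ketene still present can acylate the new para phenol of ring A, if aromatisation already starts at 110 °C.

All four stem from the aryl ester being both slower to form and easier to lose than the alkyl esters for which the cascade is established.

The fallback uses known chemistry only. It sets out from 11 and 8 and comes back to the route at 15, so that step 9 is no longer needed. Compound 11 is aromatised with the dioxinone left closed (Et3N, CH2Cl2, 20 °C) to 7-hydroxy-2,2-dimethyl-5-[(2-pentyl-1,3-dioxolan-2-yl)methyl]-4H-1,3-benzodioxin-4-one F1. This is methylated (MeI, K2CO3, acetone) to 7-methoxy-2,2-dimethyl-5-[(2-pentyl-1,3-dioxolan-2-yl)methyl]-4H-1,3-benzodioxin-4-one F2. Saponification (KOH, aq. DMSO) gives 2-hydroxy-4-methoxy-6-[(2-pentyl-1,3-dioxolan-2-yl)methyl]benzoic acid F3. F3 is then esterified with 8 by N,N'-dicyclohexylcarbodiimide in toluene. The ketal removes the internal nucleophile that spoils this coupling in Alternative 1.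

**Step 4.** Three things can go wrong.
- Hydroxide may attack the enol-ether carbon C3' instead of the lactone carbonyl, with loss of the methyl group.
- The opened C5'–C7' diketone may suffer retro-Claisen cleavage in warm aqueous base.
- The aldol closure may be slow, because the nucleophile is only the minor, vinylogous tautomer of the diketonate.

The fallback sets out from 11 and comes back at 8. It builds ring B by the established alcohol version of the ketene cascade instead of the pyrone transformation. Compound 11 is heated with benzyl alcohol (toluene, 110 °C) and aromatised (Cs2CO3, CH2Cl2–iPrOH, then AcOH) to benzyl 2,4-dihydroxy-6-[(2-pentyl-1,3-dioxolan-2-yl)methyl]benzoate F4. The unchelated para hydroxyl is silylated (iPr3SiCl, imidazole) to benzyl 2-hydroxy-6-[(2-pentyl-1,3-dioxolan-2-yl)methyl]-4-(triisopropylsilyloxy)benzoate F5. The chelated hydroxyl is methylated (MeI, K2CO3, DMF) to benzyl 2-methoxy-6-[(2-pentyl-1,3-dioxolan-2-yl)methyl]-4-(triisopropylsilyloxy)benzoate F6. Bu4NF then releases 8.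

**Step 7.** The strongly basic terminal carbanion of the dianion may deprotonate the α-CH2 of 3 instead of adding to it. This quenches the dianion and opens the dioxolane by β-elimination. The product is also prone to premature aromatisation on silica.

The fallback sets out from 3 and 10 and comes back at 11. It replaces the Claisen-type acylation by aldol addition and oxidation. Compound 3 is reduced (iBu2AlH, THF, −78 °C) to 2-(2-pentyl-1,3-dioxolan-2-yl)acetaldehyde F7. The dianion of 10 is added to this far better electrophile to give racemic 6-[4-hydroxy-2-oxo-5-(2-pentyl-1,3-dioxolan-2-yl)pentyl]-2,2-dimethyl-4H-1,3-dioxin-4-one F8. Dess-Martin periodinane oxidises F8 to 11.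

**Step 10.** Once C9 is free, acid-catalysed enolisation and closure of the enol oxygen on C1 can cleave the depside. The same closure on C1' can cost the benzyl ester. Incomplete hydrolysis of one of the two hindered ketals would tempt one toward harsher conditions.

The fallback sets out from 15 and comes back at 17. It inverts the end game, so that no Brønsted acid meets a keto depside. Compound 15 is first hydrogenolysed (H2, Pd/C, EtOAc) to 4-({2-hydroxy-4-methoxy-6-[(2-pentyl-1,3-dioxolan-2-yl)methyl]benzoyl}oxy)-2-methoxy-6-[(2-pentyl-1,3-dioxolan-2-yl)methyl]benzoic acid F9. Both ketals are then removed, not by hydrolysis but by exchange with dry acetone under catalysis by I2 at 20 °C.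

## Further compounds

F1 | step 8 | 7-hydroxy-2,2-dimethyl-5-[(2-pentyl-1,3-dioxolan-2-yl)methyl]-4H-1,3-benzodioxin-4-one | CCCCCC1(OCCO1)Cc1cc(O)cc2OC(C)(C)OC(=O)c12
F2 | step 8 | 7-methoxy-2,2-dimethyl-5-[(2-pentyl-1,3-dioxolan-2-yl)methyl]-4H-1,3-benzodioxin-4-one | CCCCCC1(OCCO1)Cc1cc(OC)cc2OC(C)(C)OC(=O)c12
F3 | step 8 | 2-hydroxy-4-methoxy-6-[(2-pentyl-1,3-dioxolan-2-yl)methyl]benzoic acid | CCCCCC1(OCCO1)Cc1cc(OC)cc(O)c1C(=O)O
F4 | step 4 | benzyl 2,4-dihydroxy-6-[(2-pentyl-1,3-dioxolan-2-yl)methyl]benzoate | CCCCCC1(OCCO1)Cc1cc(O)cc(O)c1C(=O)OCc1ccccc1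
F5 | step 4 | benzyl 2-hydroxy-6-[(2-pentyl-1,3-dioxolan-2-yl)methyl]-4-(triisopropylsilyloxy)benzoate | CCCCCC1(OCCO1)Cc1cc(O[Si](C(C)C)(C(C)C)C(C)C)cc(O)c1C(=O)OCc1ccccc1
F6 | step 4 | benzyl 2-methoxy-6-[(2-pentyl-1,3-dioxolan-2-yl)methyl]-4-(triisopropylsilyloxy)benzoate | CCCCCC1(OCCO1)Cc1cc(O[Si](C(C)C)(C(C)C)C(C)C)cc(OC)c1C(=O)OCc1ccccc1
F7 | step 7 | 2-(2-pentyl-1,3-dioxolan-2-yl)acetaldehyde | CCCCCC1(CC=O)OCCO1
F8 | step 7 | 6-[4-hydroxy-2-oxo-5-(2-pentyl-1,3-dioxolan-2-yl)pentyl]-2,2-dimethyl-4H-1,3-dioxin-4-one (racemic) | CCCCCC1(OCCO1)CC(O)CC(=O)CC1=CC(=O)OC(C)(C)O1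
F9 | step 10 | 4-({2-hydroxy-4-methoxy-6-[(2-pentyl-1,3-dioxolan-2-yl)methyl]benzoyl}oxy)-2-methoxy-6-[(2-pentyl-1,3-dioxolan-2-yl)methyl]benzoic acid | CCCCCC1(OCCO1)Cc1cc(OC)cc(O)c1C(=O)Oc1cc(CC2(CCCCC)OCCO2)c(C(=O)O)c(OC)c1
A1 | alternative 1 | 2-hydroxy-4-methoxy-6-(2-oxoheptyl)benzoic acid | CCCCCC(=O)Cc1cc(OC)cc(O)c1C(=O)O
A2 | alternative 1 | benzyl 4-hydroxy-2-methoxy-6-(2-oxoheptyl)benzoate | CCCCCC(=O)Cc1cc(O)cc(OC)c1C(=O)OCc1ccccc1
A3 | alternative 1 | 8-hydroxy-6-methoxy-3-pentyl-1H-isochromen-1-one | CCCCCC1=Cc2cc(OC)cc(O)c2C(=O)O1
A4 | alternative 2 | 4-(2-pentyl-1,3-dioxolan-2-yl)but-2-ynoic acid | CCCCCC1(CC#CC(=O)O)OCCO1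
A5 | alternative 2 | benzyl 2-methoxy-6-[(2-pentyl-1,3-dioxolan-2-yl)methyl]-4-{[4-(2-pentyl-1,3-dioxolan-2-yl)but-2-ynoyl]oxy}benzoate | CCCCCC1(OCCO1)CC#CC(=O)Oc1cc(CC2(CCCCC)OCCO2)c(C(=O)OCc2ccccc2)c(OC)c1
A6 | alternative 2 | 5,5-dimethyl-1,3-bis(trimethylsilyloxy)cyclohexa-1,3-diene | C[Si](C)(C)OC1=CC(O[Si](C)(C)C)=CC(C)(C)C1
A7 | alternative 3 | benzyl 4-[(2-hydroxy-4-methoxy-6-methylbenzoyl)oxy]-2-methoxy-6-methylbenzoate | COc1cc(C)c(C(=O)Oc2cc(C)c(C(=O)OCc3ccccc3)c(OC)c2)c(O)c1
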